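A first-order constant read off a falling curve misleads when what slows the fall changes from flask to flask.

| flask | substrate | reagent | remark | time |
|---|---|---|---|---|
| Wednesday's | 2 mM | 1.9 mM | run made earlier |  |
| Friday's | 2 mM | 3.5 mM | run made earlier |  |
| Sunday's | 2 mM | 8.8 mM | run made earlier |  |
| alpha | 2.0 mM | 6.00 mM |  | 30 min |
| epsilon | 2.0 mM | 8.00 mM |  | 30 min |
| zeta | 2.0 mM | 1.60 mM |  | 30 min |

| Wednesday's: time / min | Wednesday's: tris adduct / % | Friday's: time / min | Friday's: tris adduct / % | Sunday's: time / min | Sunday's: tris adduct / % |
|---|---|---|---|---|---|
| 2.50 | 0.3 | 8.00 | 0 | 4.00 | 85.5 |
| 6.00 | 0.3 | 15.0 | 0.4 | 10.0 | 71.0 |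
| 12.0 | 0 | 25.0 | 0 | 20.0 | 53.9 |
| 30.0 | 0 | 30.0 | 0.5 | 30.0 | 40.6 |

(each reading ± 0.5 percentage points)

1. which of these holds the largest part of the substrate at the end of alpha (mono adduct / substrate / tris adduct / bis adduct)
2. which of these holds the largest part of the substrate at the end of epsilon (mono adduct / substrate / tris adduct / bis adduct)
3. which of these holds the largest part of the substrate at the end of zeta (mono adduct / substrate / tris adduct / bis adduct)
4. tris adduct at the end of alpha, in percent of the substrate charged



Wednesday's and Friday's runs, at 0.950 and 1.75 equivalents, leave tris adduct within the scatter of zero, so we take the first two equivalents as going into mono and bis adduct. Sunday's run falls from 85.5% to 40.6% in spite of its excess. Our picture is that tris adduct stands in equilibrium with bis adduct and free reagent, while bis adduct, a trace, leaks into side product, keeping two reagents and returning the third. Let x be tris adduct as a fraction of the substrate charged, and S the equivalents charged less two. Free reagent is then S − x equivalents, and x falls per minute by κx/(S − x). Integrated, S times the natural log of the ratio of two x values, less their difference, equals κ times the time between them. Sunday's first and last readings, with S at 2.40, give the leak constant κ, read as 0.0515 min⁻¹ at this substrate charge; it should scale inversely with that charge.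

Alpha has S of 1.00, so its curve, taken from full tris adduct, opens steeply. By this reckoning it reaches half by 3.75 min, against 22.6 min for Sunday's. It then bends into a tail heading for zero, and we reckon 8.55% at the asked time. We therefore expect tris adduct to lead bis adduct in alpha and in epsilon. Zeta, at 0.800 equivalents, has less reagent than substrate, so there we guess mono adduct, which no run has read.

The forecast named bis adduct for alpha, bis adduct for epsilon and mono adduct for zeta, with 30% (15% to 40%) tris adduct in alpha, reasoning that there “tris formation is slower and less complete”, and our reckoning differs from it.

Of the four species asked about, the flasks give tris adduct for alpha, tris adduct for epsilon, mono adduct for zeta, and 10.5% tris adduct in alpha.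

    substrate + reagent → mono adduct (k = 210 M⁻¹ s⁻¹)
    reagent + mono adduct → bis adduct (k = 120 M⁻¹ s⁻¹)
    reagent + bis adduct ⇌ tris adduct (K = 25000 M⁻¹, k = 400 M⁻¹ s⁻¹)
    bis adduct → side product (k = 0.0430 s⁻¹)

Part of alpha's fall is the back step and the leak acting together: without the back step tris adduct stands at 91.8%, and without the leak at 86.8%. Alpha's simulated value, taken from full tris adduct, returns a leak constant of 0.0454 min⁻¹, against 0.0515 min⁻¹ read on Sunday's run. For alpha's neighbour with 0.80 mM of substrate, S is 5.50 and the constant, scaled inversely with the substrate charge and multiplied by the run time, gives 3.86, so we reckon 44.8%, and that flask holds 44.7% tris adduct.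

Readings and results come from a simulation with made-up constants, and the scatter is random.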